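**Strategy.** The upper pyran ring (ring C: O1–C2–C3–C4–C4a–C8a) is disconnected at C4–C4a. Its C4 is benzylic to ring A and to ring D, and its C3 hydroxyl is trans to the C4 aryl group: the pattern left by anti opening of a trans C3–C4 epoxide by an arene. The precursor is therefore an acyclic aryl ether, ring A–O1–C2H(aryl)–[trans-epoxide]–ring D, made from a chalcone-type enone by catalytic asymmetric epoxidation, chelation-controlled reduction and Mitsunobu etherification. A Lewis acid then triggers an intramolecular Friedel–Crafts epoxide–arene cyclisation that forms C4–C4a, closes ring C and sets C4 by inversion, while the epoxide oxygen becomes the 3-OH. The lower flavan-3,4-diol unit is completed beforehand.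

Key step: step 14

Remark: flavan numbering is used for each unit (upper unit rings A, B, C; lower unit rings D benzo, E aryl, F pyran, positions primed); CIP descriptors of some centres change between intermediates only because protecting groups alter priorities, not geometry.

Step 1
Reactants: 1 2',3',4'-trihydroxyacetophenone
Product: 2 1-[3,4-bis(benzyloxy)-2-hydroxyphenyl]ethan-1-one
Conditions: BnBr (2.1 equiv), K2CO3, DMF, rt
Reagents that add atoms: benzyl bromide, BrCc1ccccc1
Why: Williamson etherification in which the 2-hydroxyl, held in a hydrogen bond to the acetyl carbonyl, is the least acidic and least nucleophilic, so two equivalents of benzyl bromide should take only the 3- and 4-hydroxyls.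

Step 2
Reactants: 2 1-[3,4-bis(benzyloxy)-2-hydroxyphenyl]ethan-1-one
Product: 3 1-[3,4-bis(benzyloxy)-5-bromo-2-hydroxyphenyl]ethan-1-one
Conditions: NBS, MeCN, 0 °C to rt
Reagents that add atoms: N-bromosuccinimide, O=C1CCC(=O)N1Br
Why: Electrophilic aromatic bromination directed by the free phenol to its para position C5, the only other free carbon (C6) being ortho to the acetyl group and meta to the phenol.

Step 3
Reactants: 3 1-[3,4-bis(benzyloxy)-5-bromo-2-hydroxyphenyl]ethan-1-one
Product: 5 7,8-bis(benzyloxy)-6-bromo-4H-chromen-4-one, via enaminone 4 (not isolated)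
Conditions: Me2NCH(OMe)2, toluene, 100 °C; then conc. HCl, CH2Cl2, 40 °C
Reagents that add atoms: N,N-dimethylformamide dimethyl acetal, COC(OC)N(C)C
Why: Standard chromone synthesis, in which condensation of the methyl ketone with the amide acetal gives the enaminone and acid then drives 6-endo conjugate addition of the phenol and loss of dimethylamine.

Step 4
Reactants: 5 7,8-bis(benzyloxy)-6-bromo-4H-chromen-4-one; 6 [4-(benzyloxy)phenyl]boronic acid
Product: 7 (2S)-7,8-bis(benzyloxy)-2-[4-(benzyloxy)phenyl]-6-bromo-2,3-dihydro-4H-chromen-4-one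
Conditions: Pd(OCOCF3)2 (5 mol %), (R)-4-tert-butyl-2-(pyridin-2-yl)-4,5-dihydrooxazole (6 mol %), NH4PF6, H2O, ClCH2CH2Cl, 60 °C
Reagents that add atoms: none
Why: Catalytic asymmetric conjugate addition of an arylboronic acid to a chromone with a cationic divalent palladium pyridine-oxazoline catalyst; the ligand alone sets C2, the (R)-ligand being chosen because the facial sense known for cyclic enones, transposed to the chromone, predicts the 2S flavanone, and the aryl bromide should survive because no zerovalent palladium is involved.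

Step 5
Reactants: 7 (2S)-flavanone
Product: 8 (2S,4S)-7,8-bis(benzyloxy)-2-[4-(benzyloxy)phenyl]-6-bromo-3,4-dihydro-2H-chromen-4-ol
Conditions: NaBH4, THF/MeOH, 0 °C
Reagents that add atoms: none
Why: Borohydride reduction of the ketone with pseudo-axial hydride delivery, expected to give the 2,4-cis alcohol, although the C4 configuration is of no consequence because this centre is removed in step 6.

Step 6
Reactants: 8 (2S,4S)-flavan-4-ol
Product: 10 (2S)-7,8-bis(benzyloxy)-2-[4-(benzyloxy)phenyl]-6-bromo-2H-chromene, via mesylate 9 (not isolated)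
Conditions: MsCl, Et3N (4 equiv), CH2Cl2, 0 to 40 °C
Reagents that add atoms: none
Why: Dehydration by mesylation and E1-type elimination, since the C4 mesylate (benzylic, para to the O7 ether) ionises readily and loses H3 to the amine; a basic medium is chosen because acid could open the C2–O1 bond of the product and racemise C2.

Step 7
Reactants: 10 (2S)-flav-3-ene
Product: 12 (2R,3S,4S)-7,8-bis(benzyloxy)-2-[4-(benzyloxy)phenyl]-6-bromo-3,4-dihydro-2H-chromene-3,4-diyl dibenzoate, via iodobenzoate 11 (not isolated)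
Conditions: I2 (1.05 equiv), silver benzoate AgO2CPh (2.2 equiv), dry toluene, rt then 80 °C, dark
Reagents that add atoms: silver benzoate, [Ag+].[O-]C(=O)c1ccccc1
Why: Prévost reaction relayed from C2: iodine adds to the face opposite the 2-aryl group, benzoate opens the iodonium ion at benzylic C4, the C4 benzoate displaces iodide from C3 on the aryl face to give a dioxolanylium ion, and the second benzoate opens that ion at benzylic C4 with inversion, which places O3 cis to the aryl group and O4 trans to O3 (2,3-cis-3,4-trans).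

Step 8
Reactants: 13 4-(benzyloxy)benzoyl chloride; 14 tributyl(vinyl)stannane
Product: 15 1-[4-(benzyloxy)phenyl]prop-2-en-1-one
Conditions: PdCl2(PPh3)2 (2 mol %), BHT, THF, 60 °C
Reagents that add atoms: none
Why: Stille acylation (palladium-catalysed coupling of an acid chloride with a vinylstannane) gives the aryl vinyl ketone directly under neutral conditions; it is used at once in the presence of a radical inhibitor.

Step 9
Reactants: 12 lower-unit bromide dibenzoate; 15 1-[4-(benzyloxy)phenyl]prop-2-en-1-one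
Product: 16 (2R,3S,4S)-7,8-bis(benzyloxy)-2-[4-(benzyloxy)phenyl]-6-{(1E)-3-[4-(benzyloxy)phenyl]-3-oxoprop-1-en-1-yl}-3,4-dihydro-2H-chromene-3,4-diyl dibenzoate
Conditions: Pd2(dba)3 (2.5 mol %), [HP(t-Bu)3]BF4 (10 mol %), Cy2NMe, BHT, 1,4-dioxane, 70 °C
Reagents that add atoms: none
Why: Mizoroki–Heck reaction of the electron-rich aryl bromide with the terminal enone under a bulky trialkylphosphine catalyst, where syn insertion and syn β-hydride elimination should give the E enone and the amine base leaves the benzoates intact.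

Step 10
Reactants: 16 E enone
Product: 17 (2R,3S,4S)-7,8-bis(benzyloxy)-6-{(2S,3R)-3-[4-(benzyloxy)benzoyl]oxiran-2-yl}-2-[4-(benzyloxy)phenyl]-3,4-dihydro-2H-chromene-3,4-diyl dibenzoate
Conditions: La(O-i-Pr)3 (10 mol %), (S)-BINOL (10 mol %), Ph3As=O (10 mol %), t-BuOOH (1.5 equiv), 4 Å MS, THF, rt
Reagents that add atoms: tert-butyl hydroperoxide, CC(C)(C)OO
Why: Catalytic asymmetric nucleophilic (Weitz–Scheffer-type) epoxidation of a chalcone-type enone with a lanthanum–BINOL peroxide catalyst; the catalyst, not the remote lower unit, selects the enone face, the (S)-BINOL complex being the one that gives (2R,3S)-epoxy ketones from chalcones, and the E geometry is carried into the trans-epoxide.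

Step 11
Reactants: 17 trans-epoxy ketone
Product: 18 (2R,3S,4S)-7,8-bis(benzyloxy)-6-[(2S,3S)-3-{(S)-[4-(benzyloxy)phenyl](hydroxy)methyl}oxiran-2-yl]-2-[4-(benzyloxy)phenyl]-3,4-dihydro-2H-chromene-3,4-diyl dibenzoate (anti epoxy alcohol)
Conditions: Zn(BH4)2, Et2O, −20 °C
Reagents that add atoms: none
Why: Chelation-controlled reduction of an α,β-epoxy ketone, in which zinc bridges the carbonyl and epoxide oxygens and hydride enters from the face away from C4, so the anti (erythro) epoxy alcohol is expected and C2 is relayed from C3.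

Step 12
Reactants: 19 pyrogallol
Product: 20 2,2-diphenyl-1,3-benzodioxol-4-ol
Conditions: Ph2CCl2, neat, 170 °C, N2 stream
Reagents that add atoms: dichlorodiphenylmethane, ClC(Cl)(c1ccccc1)c1ccccc1
Why: Ketalisation of two adjacent phenols of the symmetrical triol with the gem-dichloride leaves one hydroxyl free, and the diphenylmethylene group is later removed by hydrogenolysis together with the benzyl ethers.

Step 13
Reactants: 18 anti epoxy alcohol; 20 2,2-diphenyl-1,3-benzodioxol-4-ol
Product: 21 (2R,3S,4S)-7,8-bis(benzyloxy)-6-[(2S,3R)-3-{(R)-[4-(benzyloxy)phenyl][(2,2-diphenyl-1,3-benzodioxol-4-yl)oxy]methyl}oxiran-2-yl]-2-[4-(benzyloxy)phenyl]-3,4-dihydro-2H-chromene-3,4-diyl dibenzoate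
Conditions: PPh3, DIAD, toluene, −20 °C to rt
Reagents that add atoms: none
Why: Mitsunobu etherification of a secondary alcohol with a phenol, where SN2 inversion at C2 turns the anti epoxy alcohol into the syn aryl ether needed for the 2,3-cis ring; low temperature and a non-polar solvent are meant to hold back ionisation of the para-alkoxybenzylic oxyphosphonium ion.

Step 14
Reactants: 21 aryl ether trans-epoxide
Product: 22 (2R,3S,4S)-7,8-bis(benzyloxy)-2-[4-(benzyloxy)phenyl]-6-{(2R,3R,4R)-2-[4-(benzyloxy)phenyl]-3-hydroxy-7,8-(diphenylmethylenedioxy)-3,4-dihydro-2H-chromen-4-yl}-3,4-dihydro-2H-chromene-3,4-diyl dibenzoate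
Conditions: BF3·OEt2 (20 mol %), CH2Cl2, −78 to −40 °C
Reagents that add atoms: none
Why: BF3 binds the epoxide oxygen and weakens the C4–O bond, which is benzylic to ring D and conjugated with its ortho and para ether oxygens; C4a of ring A (ortho to O1, para to the ketal oxygen on C7) attacks C4 opposite the departing oxygen and rearomatises, an intramolecular Friedel–Crafts epoxide–arene cyclisation of the kind that turns trans-3-arylglycidyl aryl ethers into trans-4-arylchroman-3-ols. Ring C closes in the 6-endo-tet mode (both epoxide carbons end inside the ring), the 5-exo alternative at C3 being disfavoured because C3 has no cation-stabilising group. C4 is the only new stereocentre and is fixed by the epoxide: anti opening of the trans-epoxide places the ring D aryl trans to O3 (4β), so C4 is relayed from C3, while C2 and C3 are carried over unchanged and end cis. The step needs C4 over C3 regioselectivity (secured by the doubly oxygen-activated benzylic position), attack by C4a only (the one activated arene carbon within reach; the ortho carbons of ring B are meta to their oxygen) and selectivity for the epoxide over the lower C4' benzoate (secured by catalytic acid at low temperature and the sluggish ionisation of a 7,8-dioxygenated flavan at C4).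

Step 15
Reactants: 22 cyclised dibenzoate
Product: 23 (2R,3R,4S)-7,8-bis(benzyloxy)-2-[4-(benzyloxy)phenyl]-6-{(2R,3R,4R)-2-[4-(benzyloxy)phenyl]-3-hydroxy-7,8-(diphenylmethylenedioxy)-3,4-dihydro-2H-chromen-4-yl}-3,4-dihydro-2H-chromene-3,4-diol
Conditions: K2CO3, MeOH/THF, rt
Reagents that add atoms: none
Why: Base-catalysed transesterification (Zemplén-type methanolysis) removes both benzoates as methyl benzoate without touching benzyl ethers, ketal or any stereocentre, and is done before the air- and base-sensitive phenols are set free.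

Step 16
Reactants: 23 protected triol
Product: 24 (2R,3R,4S)-2-(4-hydroxyphenyl)-6-[(2R,3R,4S)-3,7,8-trihydroxy-2-(4-hydroxyphenyl)-3,4-dihydro-2H-chromen-4-yl]-3,4-dihydro-2H-chromene-3,4,7,8-tetrol
Conditions: H2 (1 atm), Pd(OH)2/C, THF/MeOH, rt
Reagents that add atoms: none
Why: Catalytic hydrogenolysis cleaves the four benzyl ethers and the diphenylmethylene ketal, while the benzylic C–O bonds at C2, C2' and C4' and the diarylmethine C4 are expected to survive under neutral conditions at one atmosphere.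

**Compound list**

1 | 2',3',4'-trihydroxyacetophenone | CC(=O)c1ccc(O)c(O)c1O | starting material
2 | 1-[3,4-bis(benzyloxy)-2-hydroxyphenyl]ethan-1-one | CC(=O)c1ccc(OCc2ccccc2)c(OCc2ccccc2)c1O | intermediate
3 | 1-[3,4-bis(benzyloxy)-5-bromo-2-hydroxyphenyl]ethan-1-one | CC(=O)c1cc(Br)c(OCc2ccccc2)c(OCc2ccccc2)c1O | intermediate
4 | (E)-1-[3,4-bis(benzyloxy)-5-bromo-2-hydroxyphenyl]-3-(dimethylamino)prop-2-en-1-one | CN(C)/C=C/C(=O)c1cc(Br)c(OCc2ccccc2)c(OCc2ccccc2)c1O | intermediate
5 | 7,8-bis(benzyloxy)-6-bromo-4H-chromen-4-one | O=c1ccoc2c(OCc3ccccc3)c(OCc3ccccc3)c(Br)cc12 | intermediate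
6 | [4-(benzyloxy)phenyl]boronic acid | OB(O)c1ccc(OCc2ccccc2)cc1 | starting material
7 | (2S)-7,8-bis(benzyloxy)-2-[4-(benzyloxy)phenyl]-6-bromo-2,3-dihydro-4H-chromen-4-one | Brc1cc2c(c(OCc3ccccc3)c1OCc1ccccc1)O[C@H](c1ccc(OCc3ccccc3)cc1)CC2=O | intermediate
8 | (2S,4S)-7,8-bis(benzyloxy)-2-[4-(benzyloxy)phenyl]-6-bromo-3,4-dihydro-2H-chromen-4-ol | Brc1cc2c(c(OCc3ccccc3)c1OCc1ccccc1)O[C@H](c1ccc(OCc3ccccc3)cc1)C[C@@H]2O | intermediate
9 | (2S,4S)-7,8-bis(benzyloxy)-2-[4-(benzyloxy)phenyl]-6-bromo-3,4-dihydro-2H-chromen-4-yl methanesulfonate | Brc1cc2c(c(OCc3ccccc3)c1OCc1ccccc1)O[C@H](c1ccc(OCc3ccccc3)cc1)C[C@@H]2OS(C)(=O)=O | intermediate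
10 | (2S)-7,8-bis(benzyloxy)-2-[4-(benzyloxy)phenyl]-6-bromo-2H-chromene | Brc1cc2c(c(OCc3ccccc3)c1OCc1ccccc1)O[C@H](c1ccc(OCc3ccccc3)cc1)C=C2 | intermediate
11 | (2R,3R,4R)-7,8-bis(benzyloxy)-2-[4-(benzyloxy)phenyl]-6-bromo-3-iodo-3,4-dihydro-2H-chromen-4-yl benzoate (iodine trans to the 2-aryl group and to the benzoate) | Brc1cc2c(c(OCc3ccccc3)c1OCc1ccccc1)O[C@H](c1ccc(OCc3ccccc3)cc1)[C@@H](I)[C@@H]2OC(=O)c1ccccc1 | intermediate
12 | (2R,3S,4S)-7,8-bis(benzyloxy)-2-[4-(benzyloxy)phenyl]-6-bromo-3,4-dihydro-2H-chromene-3,4-diyl dibenzoate (2,3-cis-3,4-trans) | Brc1cc2c(c(OCc3ccccc3)c1OCc1ccccc1)O[C@H](c1ccc(OCc3ccccc3)cc1)[C@H](OC(=O)c1ccccc1)[C@H]2OC(=O)c1ccccc1 | intermediate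
13 | 4-(benzyloxy)benzoyl chloride | O=C(Cl)c1ccc(OCc2ccccc2)cc1 | starting material
14 | tributyl(vinyl)stannane | C=C[Sn](CCCC)(CCCC)CCCC | starting material
15 | 1-[4-(benzyloxy)phenyl]prop-2-en-1-one | C=CC(=O)c1ccc(OCc2ccccc2)cc1 | intermediate
16 | (2R,3S,4S)-7,8-bis(benzyloxy)-2-[4-(benzyloxy)phenyl]-6-{(1E)-3-[4-(benzyloxy)phenyl]-3-oxoprop-1-en-1-yl}-3,4-dihydro-2H-chromene-3,4-diyl dibenzoate | O=C(/C=C/c1cc2c(c(OCc3ccccc3)c1OCc1ccccc1)O[C@H](c1ccc(OCc3ccccc3)cc1)[C@H](OC(=O)c1ccccc1)[C@H]2OC(=O)c1ccccc1)c1ccc(OCc2ccccc2)cc1 | intermediate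
17 | (2R,3S,4S)-7,8-bis(benzyloxy)-6-{(2S,3R)-3-[4-(benzyloxy)benzoyl]oxiran-2-yl}-2-[4-(benzyloxy)phenyl]-3,4-dihydro-2H-chromene-3,4-diyl dibenzoate | O=C(c1ccc(OCc2ccccc2)cc1)[C@@H]1O[C@H]1c1cc2c(c(OCc3ccccc3)c1OCc1ccccc1)O[C@H](c1ccc(OCc3ccccc3)cc1)[C@H](OC(=O)c1ccccc1)[C@H]2OC(=O)c1ccccc1 | intermediate
18 | (2R,3S,4S)-7,8-bis(benzyloxy)-6-[(2S,3S)-3-{(S)-[4-(benzyloxy)phenyl](hydroxy)methyl}oxiran-2-yl]-2-[4-(benzyloxy)phenyl]-3,4-dihydro-2H-chromene-3,4-diyl dibenzoate | O[C@@H](c1ccc(OCc2ccccc2)cc1)[C@@H]1O[C@H]1c1cc2c(c(OCc3ccccc3)c1OCc1ccccc1)O[C@H](c1ccc(OCc3ccccc3)cc1)[C@H](OC(=O)c1ccccc1)[C@H]2OC(=O)c1ccccc1 | intermediate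
19 | pyrogallol | Oc1cccc(O)c1O | starting material
20 | 2,2-diphenyl-1,3-benzodioxol-4-ol | Oc1cccc2OC(c3ccccc3)(c3ccccc3)Oc12 | intermediate
21 | (2R,3S,4S)-7,8-bis(benzyloxy)-6-[(2S,3R)-3-{(R)-[4-(benzyloxy)phenyl][(2,2-diphenyl-1,3-benzodioxol-4-yl)oxy]methyl}oxiran-2-yl]-2-[4-(benzyloxy)phenyl]-3,4-dihydro-2H-chromene-3,4-diyl dibenzoate | O(c1cccc2OC(c3ccccc3)(c3ccccc3)Oc12)[C@H](c1ccc(OCc2ccccc2)cc1)[C@@H]1O[C@H]1c1cc2c(c(OCc3ccccc3)c1OCc1ccccc1)O[C@H](c1ccc(OCc3ccccc3)cc1)[C@H](OC(=O)c1ccccc1)[C@H]2OC(=O)c1ccccc1 | intermediate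
22 | (2R,3S,4S)-7,8-bis(benzyloxy)-2-[4-(benzyloxy)phenyl]-6-{(2R,3R,4R)-2-[4-(benzyloxy)phenyl]-3-hydroxy-7,8-(diphenylmethylenedioxy)-3,4-dihydro-2H-chromen-4-yl}-3,4-dihydro-2H-chromene-3,4-diyl dibenzoate | C(c1ccccc1)Oc1ccc([C@H]2Oc3c(ccc4OC(c5ccccc5)(c5ccccc5)Oc34)[C@H](c3cc4c(c(OCc5ccccc5)c3OCc3ccccc3)O[C@H](c3ccc(OCc5ccccc5)cc3)[C@H](OC(=O)c3ccccc3)[C@H]4OC(=O)c3ccccc3)[C@H]2O)cc1 | intermediate
23 | (2R,3R,4S)-7,8-bis(benzyloxy)-2-[4-(benzyloxy)phenyl]-6-{(2R,3R,4R)-2-[4-(benzyloxy)phenyl]-3-hydroxy-7,8-(diphenylmethylenedioxy)-3,4-dihydro-2H-chromen-4-yl}-3,4-dihydro-2H-chromene-3,4-diol | C(c1ccccc1)Oc1ccc([C@H]2Oc3c(ccc4OC(c5ccccc5)(c5ccccc5)Oc34)[C@H](c3cc4c(c(OCc5ccccc5)c3OCc3ccccc3)O[C@H](c3ccc(OCc5ccccc5)cc3)[C@H](O)[C@H]4O)[C@H]2O)cc1 | intermediate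
24 | (2R,3R,4S)-2-(4-hydroxyphenyl)-6-[(2R,3R,4S)-3,7,8-trihydroxy-2-(4-hydroxyphenyl)-3,4-dihydro-2H-chromen-4-yl]-3,4-dihydro-2H-chromene-3,4,7,8-tetrol | Oc1ccc([C@H]2Oc3c(ccc(O)c3O)[C@H](c3cc4c(c(O)c3O)O[C@H](c3ccc(O)cc3)[C@H](O)[C@H]4O)[C@H]2O)cc1 | target

**Step count.** Total: 16 steps. Longest linear sequence: 14 steps (steps 1–7, 9–11, 13–16).

**Steps most likely to fail**

Step 14. The benzylic C4 cation may undergo a 1,2-hydride shift (Meinwald-type rearrangement to the C3 ketone) instead of ring closure, may be captured after full ionisation with loss of the trans relationship, or the Lewis acid may ionise the lower C4' benzoate. The fallback sets out from 21 and comes back at 22 by stepwise, thiophilic activation. The epoxide of 21 is opened at benzylic C4 with phenylmethanethiol (BnSH, LiClO4, MeCN, rt) to give the β-hydroxy sulfide F1. Treatment of F1 with AgBF4 (CH2Cl2, 0 °C) should then generate the C4 cation under neutral conditions, and ring A should close onto it anti to the free 3-hydroxyl, an intramolecular version of the thioether/silver-salt flavan-4-yl arylation, giving 22.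

Step 13. The oxyphosphonium ion of the para-alkoxybenzylic alcohol may ionise, so that the configuration at C2 is lost, or the neighbouring epoxide may take part. The fallback sets out from 17 and comes back at 21, forming the ether with retention instead of inversion. Noyori transfer hydrogenation of 17 under catalyst control (RuCl(p-cymene)[(S,S)-TsDPEN], HCO2H/Et3N) should give the syn epoxy alcohol F2, the C2 epimer of 18. Commercial 3-bromocatechol and Ph2CCl2 (neat, 170 °C) give 4-bromo-2,2-diphenyl-1,3-benzodioxole F3. Palladium-catalysed C–O coupling of F2 with F3 ([PdCl(allyl)]2, RockPhos, Cs2CO3, toluene, 90 °C) then forms the aryl ether without breaking a bond at C2 and gives 21.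

Step 7. Opening of the iodonium or dioxolanylium ion through a free C4' cation may erode the facial and regiochemical course, and the hypoiodite may iodinate an arene. The fallback sets out from 10 and comes back at 12 in four conventional operations. NBS in wet DMSO should give the trans-bromohydrin F4 (bromine anti to the 2-aryl group, hydroxyl at C4). K2CO3 in MeOH closes it to the cis-fused 3,4-epoxide F5 on the face of the 2-aryl group. Benzoic acid (toluene, 60 °C) opens F5 at benzylic C4 with inversion to the 4-benzoate 3-alcohol F6, and BzCl/pyridine/DMAP gives 12.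

**Further compounds**

F1 | step 14 | β-hydroxy sulfide: 21 with the epoxide opened at C4 by benzylsulfanyl (inversion) and free 3-OH | O(c1cccc2OC(c3ccccc3)(c3ccccc3)Oc12)[C@H](c1ccc(OCc2ccccc2)cc1)[C@H](O)[C@H](SCc1ccccc1)c1cc2c(c(OCc3ccccc3)c1OCc1ccccc1)O[C@H](c1ccc(OCc3ccccc3)cc1)[C@H](OC(=O)c1ccccc1)[C@H]2OC(=O)c1ccccc1
F2 | step 13 | syn epoxy alcohol, C2 epimer of 18 | O[C@H](c1ccc(OCc2ccccc2)cc1)[C@@H]1O[C@H]1c1cc2c(c(OCc3ccccc3)c1OCc1ccccc1)O[C@H](c1ccc(OCc3ccccc3)cc1)[C@H](OC(=O)c1ccccc1)[C@H]2OC(=O)c1ccccc1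
F3 | step 13 | 4-bromo-2,2-diphenyl-1,3-benzodioxole | Brc1cccc2OC(c3ccccc3)(c3ccccc3)Oc12
F4 | step 7 | trans-bromohydrin of 10 (3-bromo trans to the 2-aryl group, 4-hydroxy cis to it) | Brc1cc2c(c(OCc3ccccc3)c1OCc1ccccc1)O[C@H](c1ccc(OCc3ccccc3)cc1)[C@@H](Br)[C@@H]2O
F5 | step 7 | 3,4-epoxide of 10 on the face of the 2-aryl group | Brc1cc2c(c(OCc3ccccc3)c1OCc1ccccc1)O[C@H](c1ccc(OCc3ccccc3)cc1)[C@@H]3O[C@H]23
F6 | step 7 | 2,3-cis-3,4-trans 3-hydroxy 4-benzoate | Brc1cc2c(c(OCc3ccccc3)c1OCc1ccccc1)O[C@H](c1ccc(OCc3ccccc3)cc1)[C@H](O)[C@H]2OC(=O)c1ccccc1
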